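The runs were computed on assumed constants, and the scatter is random.

| flask | substrate | partner | remark | time |
|---|---|---|---|---|
| cedar | 0.93 M | 0.49 M | run made earlier |  |
| ash | 0.93 M | 0.73 M | run made earlier |  |
| elm | 0.47 M | 0.977 M | run made earlier |  |
| flask | 0.93 M | 0.977 M |  | 8.0 h |

- cedar (time / h: substrate / %, mono adduct / %, other mono adduct / %): 0.833: 75, 6, 12; 1.33: 69, 7, 9; 2.00: 65, 9, 13; 4.00: 64, 5, 15; 6.00: 61, 10, 13; 10.0: 55, 0, 14
- ash (time / h: substrate / %, mono adduct / %, other mono adduct / %): 0.833: 63, 4, 12; 1.33: 59, 5, 14; 2.00: 53, 4, 19; 4.00: 46, 7, 20; 6.00: 46, 3, 22; 10.0: 46, 8, 23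
- elm (time / h: substrate / %, mono adduct / %, other mono adduct / %): 0.833: 51, 4, 19; 2.50: 26, 6, 29; 4.00: 15, 8, 28; 6.00: 13, 6, 31; 10.0: 8, 1, 29

(readings scatter by 2 percentage points)

* how much substrate there is at 8.0 h, in percent of the substrate charged
* how much mono adduct there is at 8.0 h, in percent of the substrate charged
* how much other mono adduct there is at 8.0 h, in percent of the substrate charged
* how much double product there is at 8.0 h, in percent of the substrate charged

- Slowness in the ash run is a stop: substrate reads 46 % at 4.00 h and 46 % at 10.0 h, while the elm run, charged with more partner, still falls from 15 % to 8 % over the same hours.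
- Counting turnovers gives the quantity to carry, the partner cost, which is the moles of partner charged per mole of substrate lost once substrate stops falling; the ash run reads 1.45, with the scatter of its readings.
- The flask, now turning substrate and c(partner) into the two mono adducts and double product, has partner for 0.672 M of substrate, less than the 0.93 M charged, so partner is the limiting reagent by this reckoning, which leaves substrate at 27.7 % at 8.0 h.
- At this cost each mole of partner charged turns over 0.690 mole of substrate in the flask.
- The forecast stands higher on substrate, with 33 %, and gives mono adduct 6 %, other mono adduct 24 % and double product 37 %, “with double product taken as the remainder of the balance”.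

    partner + other mono adduct → double product + by-product (k = 3.52 × 10⁻⁵ /M/s)
    substrate + partner → mono adduct + by-product (k = 1.84 × 10⁻⁴ /M/s)
    partner ⇌ dormant form (K = 1.50, k = 4.47 × 10⁻⁵ /s)
    substrate + partner → other mono adduct + by-product (k = 1.19 × 10⁻⁴ /M/s)
    mono adduct ⇌ isomer of the product (K = 1.74, k = 0.00344 /s)
    partner + mono adduct → double product + by-product (k = 0.00104 /M/s)

The flask at 8.00 h holds substrate 31.1 %, mono adduct 6.79 %, other mono adduct 25.0 % and double product 25.3 %, with partner at 1.5 % of its charge and dormant form at 0.0866 M, and the partner charged per mole of substrate lost so far comes to 1.53. The neighbour flask with 1.6 M of substrate holds 53.0 % of it where the carried cost gave 58.0 %, its own partner charged per mole of substrate lost being 1.30. Mono adduct has a half-life of 0.056 h toward the isomer of the product, forward step alone, shorter than its 0.19 h toward double product at the charged concentrations. The flask at 8.00 h holds 11.8 % of that isomer.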